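At late times the target in these flasks is a small remainder beside a large stock of unused starting material, so I read the two together.

| flask | starting material | reagent in the second phase | protic impurity | remark | time | volume of the second phase over the first |
|---|---|---|---|---|---|---|
| amber | 0.20 M | 0.26 M | 5.6 mM | run made earlier |  |  |
| teal | 0.20 M | 0.26 M | 8.8 mM | run made earlier |  |  |
| green | 0.20 M | 0.39 M | 4 mM | run made earlier |  |  |
| flask | 0.20 M | 0.260 M | 4.00 mM |  | 6.0 h | 2.0 |

| run | time / h | target / % | starting material / % |
|---|---|---|---|
| amber | 1.33 | 15.7 | 66.5 |
| amber | 2.50 | 11.5 | 57.4 |
| amber | 4.00 | 8.1 | 50.5 |
| amber | 5.00 | 7.6 | 48.5 |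
| amber | 6.00 | 6.8 | 46.3 |
| teal | 0.500 | 13.9 | 80.5 |
| teal | 0.833 | 16.5 | 72.4 |
| teal | 1.50 | 16.2 | 63.1 |
| teal | 3.00 | 10.7 | 53.7 |
| teal | 6.00 | 5.1 | 45.6 |
| green | 0.500 | 19.1 | 76.7 |
| green | 1.50 | 17.4 | 50.7 |
| green | 3.00 | 10.4 | 36.8 |
| green | 4.00 | 7.0 | 30.1 |
| green | 6.00 | 4.9 | 24.8 |

(standard deviation of a reading: 0.5 percentage points)

- in the second phase: reagent in the second phase; everything else is in the first
- charges count per volume of the first phase; a concentration in a rate is the amount of a species over the volume of its own phase; every rate counts per litre of the first phase
- the numbers in the tables scatter with a standard deviation of 0.5 percentage points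
- the earlier runs hold the two phases in the same ratio of volumes as the flask asked about

- birch: doubling the transfer coefficient of the reagent in the second phase, all else as stated
- larch: doubling the amount of reagent in the second phase, all else as stated

* target at 6.0 h, in percent of the starting material charged
* the change that raises the amount of target at 6.0 h, in percent of the starting material charged most ("none" if none brings more than 2 percentage points) (birch / larch / none)
* amount of target at 6.0 h, in percent of the starting material charged, after birch

My bench rule says the protic impurity costs its own charge of starting material, one for one. Its zero is the case where amber and teal are the same run twice, since they differ in the impurity charge. Pooled, they give 0.129 for the late ratio, target over starting material as fractions of the charge at 6.00 h. The extra impurity in teal is 1.60% of the charge, worth 0.21 percentage points of target at that ratio. The gap reads 1.7 points against a scatter of 0.5 points per reading, so the rule does not reach it, and I treat it, uneasily, as noise.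

The late ratio stops holding when the reagent charge moves. Green has 1.50 times the reagent charge of amber, and a smaller impurity charge as well, and its late ratio reads 1.53 times the pooled one, so I hold the ratio to one reagent charge. The flask has amber's reagent charge and impurity worth 2.00% of the charge. With starting material at the mean of amber and teal, I reckon 5.94% of target. Green's 4.9% promises no gain from more reagent.

The forecast stands higher than my reckoning, at 8% (7% to 9.2%), with 6.5% after birch (4.3% to 8.6%) and the choice none: “Neither change helps”.

The flask gives 5.80%, 5.01% after birch, and the choice none.

    reagent in the reaction phase + target → over-reacted product (k = 17.2 M⁻¹ h⁻¹)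
    starting material + protic impurity → quenched substrate (k = 617 M⁻¹ h⁻¹)
    reagent in the reaction phase ⇌ reagent in the second phase, rate k3*([reagent in the reaction phase] - [reagent in the second phase]/K3) per volume of the first phase (partition coefficient = 0.509, kL = 0.881 h⁻¹)
    reagent in the reaction phase ⇌ dormant form (K = 1.90, k = 0.0532 h⁻¹)
    starting material + reagent in the reaction phase ⇌ target (K = 5.32 M⁻¹, k = 23.8 M⁻¹ h⁻¹)

In the flask at 6.00 h the step from starting material and reagent in the reaction phase to target, taken by itself with both directions together, relaxes with a half-life of 0.0951 h, short against the 6.0 h of the run and shorter than the 8.54 h of the exchange with the dormant form; I call that a pre-equilibrium. The flask's late ratio is 0.124. Scaled by the fall of reagent in the reaction phase to 0.273 of its level at 6.00 h, and set on the 39.6% of starting material then standing, my 0.129 gives 1.40% of target for this flask left until 25 h, which holds 1.39%.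

(The readings are simulated with constants of no real substance, noise included.)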